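- 3 questions stand on this flask, and one balance carries the reckoning here: that of the left-handed substrate, with 1.50 equiv of partner against it; the right-handed side stands outside this balance.

| flask | left-handed substrate | right-handed substrate | partner | free catalyst | remark | time |
|---|---|---|---|---|---|---|
| beta | 0.70 M | 0.70 M | 1.5 equiv | 0.5 mol% | run made earlier |  |
| eta | 1.1 M | 1.1 M | 1.5 equiv | 0.5 mol% | run made earlier |  |
| flask | 0.50 M | 0.50 M | 1.50 equiv | 0.5 mol% |  | 8.0 h |

- beta (time / h: left-handed substrate / %, right-handed substrate / %, left-handed product / %): 1.00: 48.4, 50.9, 4.2; 2.00: 43.5, 48.8, 6.2; 3.00: 40.4, 49.1, 8.3; 4.00: 38.6, 48.4, 11.4; 5.00: 36.5, 48.6, 12.5; 6.00: 35.8, 49.8, 15.4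
- eta (time / h: left-handed substrate / %, right-handed substrate / %, left-handed product / %): 0.500: 47.8, 51.3, 2.8; 0.833: 47.8, 49.4, 5.7; 1.33: 46.4, 50.0, 5.8; 2.00: 41.1, 49.1, 7.4; 3.00: 38.8, 49.3, 11.3; 4.00: 35.0, 48.2, 15.5; 6.00: 30.1, 49.4, 19.3

(readings scatter by 1 percentage point)

- part of the left-handed substrate and right-handed substrate charged together that has reacted at 8.0 h
- excess of left-handed product over right-handed product in the product at 8.0 h
- excess of right-handed substrate over left-handed substrate among what is left of the two at 8.0 h

- free catalyst is single-handed; left-handed substrate and right-handed substrate are mirror images of each other, charged as a racemate, each of them at the stated concentration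
- an excess is the difference of the two amounts in percent of their sum
- an excess is below zero if the other one leads

- Let f be the fraction of charged left-handed substrate still free, and treat its loss as pseudo-first-order.
- Turn the concentration first. By hand, with equivalents and loading held, partner and catalyst grow with the charge, so expect minus ln f per hour to grow in step with it.
- Test that on the last readings. Per molar charged they give 0.0795 M⁻¹ h⁻¹ in beta and 0.0769 M⁻¹ h⁻¹ in eta, close.
- Carry their mean, the charge constant: minus ln f per hour per molar of left-handed substrate charged, 0.0782 M⁻¹ h⁻¹.
- Turn the partner next. Beta and eta both hold 1.5 equiv, so assume by hand that the exponent follows the partner charged.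
- Leave the loading: beta, eta and this flask all stand at 0.5 mol%.
- Reckon this flask: f comes to 73.1 %, so by this balance, with the right-handed loss left aside, 13.4 % of the two substrates charged together has reacted, below the forecast's 16.6 %.
- Read the forecast: 16.6 %, 89 % and 17.5 % for c, eP and eS, with the remark “The right-handed loss is barely resolved”.
- See what this flask gives: 15.4 %, 94.8 % and 17.0 %. The forecast's c and eS hold, and its eP falls 5.8 percentage points short.

    free catalyst + left-handed substrate ⇌ catalyst intermediate A (K = 3.20 M⁻¹, k = 140 M⁻¹ h⁻¹)
    free catalyst + right-handed substrate ⇌ catalyst intermediate B (K = 3.00 M⁻¹, k = 1200 M⁻¹ h⁻¹)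
    partner + catalyst intermediate A → free catalyst + left-handed product (k = 54.0 M⁻¹ h⁻¹)
    partner + catalyst intermediate B → free catalyst + right-handed product (k = 0.750 M⁻¹ h⁻¹)
    partner → decomposed reagent (k = 0.0270 h⁻¹)
    partner + free catalyst → spent catalyst (k = 0.0330 M⁻¹ h⁻¹)



- In this flask, partner and catalyst intermediate A made left-handed product, reaching 14.9 % at 8.00 h, while catalyst intermediate B held 44.2 % of the catalyst and gave 0.399 % of right-handed product. Partner stood at 62 % of its charge by then, and the 70 % of left-handed substrate left makes the charge constant 0.0886 M⁻¹ h⁻¹, more than the 0.0782 M⁻¹ h⁻¹ carried.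
- Carry the charge constant as this flask gave it, 0.0886 M⁻¹ h⁻¹, to the neighbour flask with 0.600 equiv of partner: scaled by partner, f comes to 86.8 %. The computed neighbour keeps 84 %, with c 8.03 % and eP 96.4 %.

The numbers in the tables are calculated with constants of no real substance, and the scatter is random.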